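**Retrosynthetic overview**
1. The target comes from a sulfated trans-2-aryl-2,3-dihydrobenzofuran-3-carboxylate. The side-chain alcohol is sulfated while the carbon on C3 is still CO2Me and the ring B phenol is a pivalate. One LiBH4 step then reveals both CH2OH and ArOH.
2. The key disconnection is C3–C3a. The five-membered ring arises by ring contraction of a (2S)-flavanone. PhI(OAc)2 makes the enol carbon C3 electrophilic (an enolonium equivalent), and the ipso carbon of ring A attacks it in a 1,2-aryl shift. C4 becomes the ester carbon.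
3. The C2–aryl bond comes from chromone plus arylboronic acid by enantioselective Pd-catalysed conjugate addition. This is the only external source of chirality.
4. The chromone comes from an o-hydroxyacetophenone (one carbon from DMF dimethyl acetal), which comes from dihydroconiferyl alcohol by Fries rearrangement.
5. Ring order: both benzene rings are bought. The six-membered pyranone is closed first and is then contracted to the dihydrofuran.

Assumption: the target is the free hydrogen sulfate as drawn, released from its sodium salt by cold acidification in the last work-up; the sodium salt 13 is the better storage form.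

**Step 1**
Reactants: 1 4-(3-hydroxypropyl)-2-methoxyphenol (dihydroconiferyl alcohol)
Product: 3 3-(3-acetyl-4-hydroxy-5-methoxyphenyl)propyl acetate, via diacetate 2 (not isolated)
Conditions: AcCl (2.3 equiv), PhCl, 0 °C → rt; TiCl4 (3.5 equiv), 110 °C, 4 h; 1 M HCl
Reagents that add atoms: acetyl chloride, CC(=O)Cl
Why: O-acetylation followed by a Lewis-acid Fries rearrangement, in which TiCl4 chelated by the guaiacyl O,O pair switches off the methoxy group as a director and delivers the acylium ion to the only free position ortho to the phenolate oxygen (para is blocked by the side chain), the chelated o-hydroxyaryl ketone being the thermodynamic sink and no stereocentre being formed.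

**Step 2**
Reactants: 3 3-(3-acetyl-4-hydroxy-5-methoxyphenyl)propyl acetate
Product: 5 6-(3-hydroxypropyl)-8-methoxy-4H-chromen-4-one, via enaminone 4 (not isolated)
Conditions: Me2NCH(OMe)2 (2.5 equiv), PhMe, 100 °C; evaporate; conc. HCl, MeOH, reflux, 2 h
Reagents that add atoms: N,N-dimethylformamide dimethyl acetal, COC(OC)N(C)C
Why: Enaminone condensation of the methyl ketone with the amide acetal and acid-induced addition–elimination by the ortho phenol is the standard chromone synthesis, and the refluxing methanolic HCl transesterifies the primary acetate at the same time, so the side-chain alcohol is free from here on.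

**Step 3**
Reactants: 6 (4-hydroxy-3-methoxyphenyl)boronic acid
Product: 7 [3-methoxy-4-(pivaloyloxy)phenyl]boronic acid
Conditions: t-BuCOCl (1.1 equiv), Et3N (1.3 equiv), 4-(dimethylamino)pyridine (5 mol %), THF, 0 °C → rt; dilute aq. HCl wash
Reagents that add atoms: pivaloyl chloride, CC(C)(C)C(=O)Cl
Why: Simple phenol O-acylation (any boron mixed anhydride is hydrolysed on work-up), chosen because the acid-stable, electron-withdrawing pivalate shields ring B from the trivalent iodine oxidant, lowers its migratory aptitude and the tendency of C2 to ionise, and is removed without an extra step in the final hydride reduction.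

**Step 4**
Reactants: 5 6-(3-hydroxypropyl)-8-methoxy-4H-chromen-4-one; 7 [3-methoxy-4-(pivaloyloxy)phenyl]boronic acid (2 equiv)
Product: 8 4-[(2S)-6-(3-hydroxypropyl)-8-methoxy-4-oxochroman-2-yl]-2-methoxyphenyl pivalate
Conditions: Pd(OCOCF3)2 (5 mol %), (R)-t-BuPyOx [(R)-4-tert-butyl-2-(pyridin-2-yl)-4,5-dihydrooxazole] (6 mol %), NH4PF6 (30 mol %), H2O (5 equiv), ClCH2CH2Cl, 60 °C, 18 h
Reagents that add atoms: none
Why: Asymmetric conjugate addition of an arylboronic acid to a chromone under cationic divalent palladium–pyridinooxazoline catalysis (enantio-determining migratory insertion, then protonolysis of the palladium enolate) sets C2 as S, the (R)-ligand being taken because the (S)-ligand arylates cyclic enones on the face that corresponds to 2R here (an assignment by analogy that must be confirmed on 8, the other ligand antipode serving if the sense proves opposite), and the neutral medium avoids the base-induced ring opening that racemises flavanones.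

**Step 5 (key step)**
Reactants: 8 4-[(2S)-6-(3-hydroxypropyl)-8-methoxy-4-oxochroman-2-yl]-2-methoxyphenyl pivalate
Product: 11 methyl (2S,3S)-5-(3-hydroxypropyl)-7-methoxy-2-[3-methoxy-4-(pivaloyloxy)phenyl]-2,3-dihydro-1-benzofuran-3-carboxylate (2,3-trans), via enol ether 9 (not isolated), via alpha-iodanyl ketal 10 (not isolated)
Conditions: PhI(OAc)2 (1.2 equiv), H2SO4 (cat.), HC(OMe)3, 0 °C → rt, 2 h; then MeOH–1 M aq. HCl, rt, 1 h (frees any side-chain orthoformate or formate)
Reagents that add atoms: trimethyl orthoformate, COC(OC)OC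
Why: Hypervalent-iodine oxidative ring contraction of a flavanone (1,2-aryl migration of quasi-Favorskii type), in which the normally nucleophilic enol ether carbon C3 becomes an enolonium equivalent by C–I bond formation anti to the C2 aryl group, and the equally nucleophilic ipso carbon of ring A, whose C4–C4a bond lies antiperiplanar to the equatorial C3–I bond, migrates onto it with inversion while PhI leaves and C4 collapses to the methyl ester, so that C3–C3a is forged, the five-membered ring is made and C3 is set trans to the untouched C2 centre.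

**Step 6**
Reactants: 11 methyl (2S,3S)-5-(3-hydroxypropyl)-7-methoxy-2-[3-methoxy-4-(pivaloyloxy)phenyl]-2,3-dihydro-1-benzofuran-3-carboxylate
Product: 12 sodium 3-{(2S,3S)-7-methoxy-3-(methoxycarbonyl)-2-[3-methoxy-4-(pivaloyloxy)phenyl]-2,3-dihydro-1-benzofuran-5-yl}propyl sulfate
Conditions: SO3·pyridine (2 equiv), pyridine, 0 °C → rt; aq. NaHCO3; C18 silica
Reagents that add atoms: sulfur trioxide–pyridine complex, [O-]S(=O)(=O)[n+]1ccccc1; sodium hydrogen carbonate, [Na+].OC([O-])=O
Why: Alcohol O-sulfation with the SO3–amine complex meets a single free hydroxyl, because the carbon on C3 is still an ester and the phenol a pivalate, so the site-selectivity problem of the triol never arises and no stereocentre is touched.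

**Step 7**
Reactants: 12 sodium 3-{(2S,3S)-7-methoxy-3-(methoxycarbonyl)-2-[3-methoxy-4-(pivaloyloxy)phenyl]-2,3-dihydro-1-benzofuran-5-yl}propyl sulfate
Product: 14 3-[(2S,3R)-2-(4-hydroxy-3-methoxyphenyl)-3-(hydroxymethyl)-7-methoxy-2,3-dihydro-1-benzofuran-5-yl]propyl hydrogen sulfate, via sodium salt 13 (not isolated)
Conditions: LiBH4 (5 equiv), THF–MeOH, 0 → 40 °C, 6 h; 1 M HCl to pH 2, 0 °C; n-BuOH extraction, C18 silica
Reagents that add atoms: none
Why: Chemoselective borohydride ester reduction, in which LiBH4 turns the methyl ester into the C3 hydroxymethyl group and reductively cleaves the aryl pivalate while the anionic sulfate monoester is inert to hydride (as after hydride opening of cyclic sulfates), the weakly basic medium leaves C2 and C3 untouched (the C3 descriptor changes from S to R only through the priority change), and cold acidification releases the hydrogen sulfate.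

**Compound list**
1 | 4-(3-hydroxypropyl)-2-methoxyphenol (dihydroconiferyl alcohol) | COc1cc(CCCO)ccc1O | starting material
2 | 4-(3-acetoxypropyl)-2-methoxyphenyl acetate | COc1cc(CCCOC(C)=O)ccc1OC(C)=O | intermediate
3 | 3-(3-acetyl-4-hydroxy-5-methoxyphenyl)propyl acetate | COc1cc(CCCOC(C)=O)cc(C(C)=O)c1O | intermediate
4 | 3-{3-[(E)-3-(dimethylamino)prop-2-enoyl]-4-hydroxy-5-methoxyphenyl}propyl acetate | COc1cc(CCCOC(C)=O)cc(C(=O)/C=C/N(C)C)c1O | intermediate
5 | 6-(3-hydroxypropyl)-8-methoxy-4H-chromen-4-one | COc1cc(CCCO)cc2c(=O)ccoc12 | intermediate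
6 | (4-hydroxy-3-methoxyphenyl)boronic acid | COc1cc(B(O)O)ccc1O | starting material
7 | [3-methoxy-4-(pivaloyloxy)phenyl]boronic acid | COc1cc(B(O)O)ccc1OC(=O)C(C)(C)C | intermediate
8 | 4-[(2S)-6-(3-hydroxypropyl)-8-methoxy-4-oxochroman-2-yl]-2-methoxyphenyl pivalate | COc1cc([C@H]2Oc3c(OC)cc(CCCO)cc3C(=O)C2)ccc1OC(=O)C(C)(C)C | intermediate
9 | 4-[(2S)-6-(3-hydroxypropyl)-4,8-dimethoxy-2H-chromen-2-yl]-2-methoxyphenyl pivalate | COc1cc([C@H]2Oc3c(OC)cc(CCCO)cc3C(OC)=C2)ccc1OC(=O)C(C)(C)C | intermediate
10 | 4-{(2R,3R)-3-[acetoxy(phenyl)-λ3-iodanyl]-6-(3-hydroxypropyl)-4,4,8-trimethoxychroman-2-yl}-2-methoxyphenyl pivalate (aryl and iodine trans; the C2 descriptor changes only because iodine raises the rank of C3) | COc1cc([C@H]2Oc3c(OC)cc(CCCO)cc3C(OC)(OC)[C@@H]2I(OC(C)=O)c2ccccc2)ccc1OC(=O)C(C)(C)C | intermediate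
11 | methyl (2S,3S)-5-(3-hydroxypropyl)-7-methoxy-2-[3-methoxy-4-(pivaloyloxy)phenyl]-2,3-dihydro-1-benzofuran-3-carboxylate (trans) | COc1cc([C@H]2Oc3c(OC)cc(CCCO)cc3[C@@H]2C(=O)OC)ccc1OC(=O)C(C)(C)C | intermediate
12 | sodium 3-{(2S,3S)-7-methoxy-3-(methoxycarbonyl)-2-[3-methoxy-4-(pivaloyloxy)phenyl]-2,3-dihydro-1-benzofuran-5-yl}propyl sulfate | COc1cc([C@H]2Oc3c(OC)cc(CCCOS(=O)(=O)[O-])cc3[C@@H]2C(=O)OC)ccc1OC(=O)C(C)(C)C.[Na+] | intermediate
13 | sodium 3-[(2S,3R)-2-(4-hydroxy-3-methoxyphenyl)-3-(hydroxymethyl)-7-methoxy-2,3-dihydro-1-benzofuran-5-yl]propyl sulfate | COc1cc([C@H]2Oc3c(OC)cc(CCCOS(=O)(=O)[O-])cc3[C@@H]2CO)ccc1O.[Na+] | intermediate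
14 | 3-[(2S,3R)-2-(4-hydroxy-3-methoxyphenyl)-3-(hydroxymethyl)-7-methoxy-2,3-dihydro-1-benzofuran-5-yl]propyl hydrogen sulfate | COc1cc([C@H]2Oc3c(OC)cc(CCCOS(=O)(=O)O)cc3[C@@H]2CO)ccc1O | target

**Step count**
Total steps: 7.
Longest linear sequence: 6 (steps 1, 2, 4, 5, 6, 7; 1 → 3 → 5 → 8 → 11 → 12 → 14).

**Three steps most likely to fail**

Step 5, the ring contraction.
- Possible failures are dehydrogenation to the flavone, a ring B shift to the isoflavone, cis-3-methoxylation, and acid-induced erosion of ee at C2.
- The fallback sets out from 8 and returns at 11. It replaces the transient iodane by an isolable enolonium equivalent.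
- Compound 8 is brominated with PhNMe3Br3 in THF to the 2,3-trans 3-bromoflavanone F1.
- This is converted with HC(OMe)3, MeOH and p-toluenesulfonic acid into the bromo dimethyl ketal F2.
- Heating the ketal with ZnBr2 (10 mol %) in toluene at 100 °C triggers the same antiperiplanar 1,2-aryl shift with inversion. Loss of MeBr gives 11.

Step 4, the asymmetric conjugate addition.
- Possible failures are sluggish insertion with the 8-methoxychromone, protodeboronation, reduction of the catalyst to palladium black by the free alcohol, and a sense of induction that rests on analogy.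
- The fallback sets out from 5 and 7 and returns at 8. It uses resolution in place of asymmetric catalysis.
- Pd(OCOCF3)2 with 2,2'-bipyridine gives the racemic flavanone F3.
- Transfer-hydrogenative kinetic resolution follows, with RuCl(p-cymene)[(R,R)-TsDPEN] and HCO2H/Et3N in EtOAc.
- This reduces the 2R ketone to the separable (2R,4R)-cis-flavan-4-ol F4 and leaves (2S)-8 unreacted.

Step 1, the Fries rearrangement.
- Possible failures are acylation para to the methoxy group, demethylation, and side-chain chloride formation.
- The fallback sets out from 1 and returns at 5. It builds the ketone by an ortho-specific route.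
- Magnesium-mediated formylation (MgCl2, Et3N, paraformaldehyde, MeCN, reflux) gives the salicylaldehyde F5.
- MeMgBr (3.5 equiv, THF) gives the racemic benzylic alcohol F6.
- MnO2 in CH2Cl2 oxidises only the benzylic position, giving the hydroxy ketone F7.
- Under the conditions of step 2 this passes through the enaminone F8 to 5.

**Further compounds**
F1 | step 5 | 4-[(2R,3R)-3-bromo-6-(3-hydroxypropyl)-8-methoxy-4-oxochroman-2-yl]-2-methoxyphenyl pivalate (2,3-trans) | COc1cc([C@H]2Oc3c(OC)cc(CCCO)cc3C(=O)[C@@H]2Br)ccc1OC(=O)C(C)(C)C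
F2 | step 5 | 4-[(2R,3R)-3-bromo-6-(3-hydroxypropyl)-4,4,8-trimethoxychroman-2-yl]-2-methoxyphenyl pivalate (2,3-trans) | COc1cc([C@H]2Oc3c(OC)cc(CCCO)cc3C(OC)(OC)[C@@H]2Br)ccc1OC(=O)C(C)(C)C
F3 | step 4 | racemic 4-[6-(3-hydroxypropyl)-8-methoxy-4-oxochroman-2-yl]-2-methoxyphenyl pivalate | COc1cc(C2Oc3c(OC)cc(CCCO)cc3C(=O)C2)ccc1OC(=O)C(C)(C)C
F4 | step 4 | 4-[(2R,4R)-4-hydroxy-6-(3-hydroxypropyl)-8-methoxychroman-2-yl]-2-methoxyphenyl pivalate (2,4-cis) | COc1cc([C@@H]2Oc3c(OC)cc(CCCO)cc3[C@H](O)C2)ccc1OC(=O)C(C)(C)C
F5 | step 1 | 2-hydroxy-5-(3-hydroxypropyl)-3-methoxybenzaldehyde | COc1cc(CCCO)cc(C=O)c1O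
F6 | step 1 | 2-(1-hydroxyethyl)-4-(3-hydroxypropyl)-6-methoxyphenol (racemic) | COc1cc(CCCO)cc(C(C)O)c1O
F7 | step 1 | 1-[2-hydroxy-5-(3-hydroxypropyl)-3-methoxyphenyl]ethanone | COc1cc(CCCO)cc(C(C)=O)c1O
F8 | step 1 | (E)-3-(dimethylamino)-1-[2-hydroxy-5-(3-hydroxypropyl)-3-methoxyphenyl]prop-2-en-1-one | COc1cc(CCCO)cc(C(=O)/C=C/N(C)C)c1O
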